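**Strategy.** Ring C (the 4-pyranone) is assembled around its C4 carbonyl carbon, which is supplied by carbon monoxide. A palladium-catalysed three-component carbonylative annulation joins 2-iodo-3,4,5-trimethoxyphenol (ring A), CO and 3-ethynyl-2,5,6-trimethoxyphenol (ring B), forming C4a–C4, C4–C3 and O1–C2 in one operation. The step exploits the ortho relationship of O1 and C4 on ring A and the mirror symmetry of 3,4,5-trimethoxyphenol, whose two ortho positions are equivalent, so the iodide that marks C4a needs no regiocontrol. The precursors are two simple phenols. A final chelation-controlled cleavage of the C5 methyl ether gives the target.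

Key step: step 5

Remark: the 3'-hydroxyl, flanked by two methoxy groups, is carried unprotected from step 3 onward. The target has no stereocentre.

**Step 1**
Reactants: 1 3,4,5-trimethoxyphenol
Product: 2 2-iodo-3,4,5-trimethoxyphenol
Conditions: NIS (1.0 equiv), CH2Cl2, −20 → 0 °C, dark
Reagents that add atoms: N-iodosuccinimide, O=C1CCC(=O)N1I
Why: Electrophilic aromatic iodination ortho to the phenol, where C2 and C6 are equivalent by symmetry and the para position is blocked, so a single mono-iodide should form if one equivalent of NIS is used cold.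

**Step 2**
Reactants: 3 1-bromo-2,4,5-trimethoxybenzene; 4 ethynyltriisopropylsilane
Product: 5 triisopropyl[(2,4,5-trimethoxyphenyl)ethynyl]silane
Conditions: PdCl2(MeCN)2 (2 mol %), XPhos (6 mol %), Cs2CO3, MeCN, 80 °C
Reagents that add atoms: none
Why: Copper-free Sonogashira coupling, in which the bulky electron-rich phosphine should allow oxidative addition into the electron-rich ortho-substituted aryl bromide, and the triisopropylsilyl group keeps the alkyne inert toward the organolithium of step 3.

**Step 3**
Reactants: 5 triisopropyl[(2,4,5-trimethoxyphenyl)ethynyl]silane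
Product: 8 2,3,6-trimethoxy-5-[(triisopropylsilyl)ethynyl]phenol, via C3 aryllithium 6 (not isolated), via lithium aryltrimethoxyborate 7 (not isolated)
Conditions: n-BuLi, TMEDA, THF, −20 → 0 °C; B(OMe)3, −78 °C → rt; 30% H2O2, AcOH, 0 °C → rt
Reagents that add atoms: hydrogen peroxide, OO
Why: Directed ortho-metalation, borylation and peroxide oxidation, in which C3–H between the two methoxy groups (cooperative lithium coordination and inductive acidification) should be removed in preference to C6–H, which has only one methoxy neighbour.

**Step 4**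
Reactants: 8 2,3,6-trimethoxy-5-[(triisopropylsilyl)ethynyl]phenol
Product: 9 3-ethynyl-2,5,6-trimethoxyphenol
Conditions: TBAF (2.2 equiv), THF, 0 °C → rt; AcOH quench
Reagents that add atoms: none
Why: Fluoride-induced protodesilylation of the alkynylsilane, driven by the Si–F bond, with the phenol carried as its phenoxide and protonated again on quench.

**Step 5**
Reactants: 2 2-iodo-3,4,5-trimethoxyphenol; 9 3-ethynyl-2,5,6-trimethoxyphenol; 10 carbon monoxide
Product: 13 3'-hydroxy-5,6,7,2',4',5'-hexamethoxyflavone, via ynone 11 (not isolated), via enaminone 12 (not isolated)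
Conditions: PdCl2(PPh3)2 (5 mol %), dppp (5 mol %), thiourea (5 mol %), Et2NH (solvent), DBU (2 equiv), CO (1 atm), 40 °C, slow addition of 9
Reagents that add atoms: none
Why: Zerovalent palladium inserts into the C–I bond of 2, CO migratory insertion gives an aroyl divalent palladium iodide, and the amine-deprotonated alkyne 9 is transferred to it so that reductive elimination releases the o-hydroxyaryl ynone 11 (copper-free carbonylative Sonogashira coupling). Et2NH then adds reversibly to the ynone β-carbon to give enaminone 12, and the ortho phenoxide displaces the amine by addition–elimination, closing ring C in a 6-endo mode (net 6-endo-dig oxa-Michael closure). The closest known reaction type is the palladium-catalysed carbonylative annulation of o-iodophenols with terminal arylacetylenes to flavones. No stereocentre is formed. The step needs CO insertion to precede alkyne transfer (otherwise a benzofuran results), which the CO-saturated medium, the slow addition of 9 and the readily migrating electron-rich aryl group should secure, and it needs 6-endo over 5-exo closure (aurone), which the enaminone pathway secures by placing the leaving group on C2. The 3'-hydroxyl of 9 is meta to the alkyne and flanked by two methoxy groups, so it can neither cyclise nor compete well for the acylpalladium.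

**Step 6**
Reactants: 13 3'-hydroxy-5,6,7,2',4',5'-hexamethoxyflavone
Product: 15 psiadiarabicin (5,3'-dihydroxy-6,7,2',4',5'-pentamethoxyflavone), via aryloxydichloroborane 14 (not isolated)
Conditions: BCl3 (3 equiv), CH2Cl2, −78 → 0 °C; then H2O, 0 °C
Reagents that add atoms: none
Why: Chelation-controlled Lewis-acid ether cleavage, in which boron held between the C4 carbonyl and O5 in a six-membered chelate should activate only the peri C5 methyl ether for chloride attack at the methyl carbon, while the 3'-phenol is only converted to its dichloroborane ester and returns on hydrolysis.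

**Compound list**
1 | 3,4,5-trimethoxyphenol | COc1cc(O)cc(OC)c1OC | starting material
2 | 2-iodo-3,4,5-trimethoxyphenol | COc1cc(O)c(I)c(OC)c1OC | intermediate
3 | 1-bromo-2,4,5-trimethoxybenzene | COc1cc(OC)c(Br)cc1OC | starting material
4 | ethynyltriisopropylsilane | C#C[Si](C(C)C)(C(C)C)C(C)C | starting material
5 | triisopropyl[(2,4,5-trimethoxyphenyl)ethynyl]silane | COc1cc(OC)c(C#C[Si](C(C)C)(C(C)C)C(C)C)cc1OC | intermediate
6 | {2,3,6-trimethoxy-5-[(triisopropylsilyl)ethynyl]phenyl}lithium | [Li]c1c(OC)c(OC)cc(C#C[Si](C(C)C)(C(C)C)C(C)C)c1OC | intermediate (not isolated)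
7 | lithium trimethoxy{2,3,6-trimethoxy-5-[(triisopropylsilyl)ethynyl]phenyl}borate | [Li+].CO[B-](OC)(OC)c1c(OC)c(OC)cc(C#C[Si](C(C)C)(C(C)C)C(C)C)c1OC | intermediate (not isolated)
8 | 2,3,6-trimethoxy-5-[(triisopropylsilyl)ethynyl]phenol | Oc1c(OC)c(OC)cc(C#C[Si](C(C)C)(C(C)C)C(C)C)c1OC | intermediate
9 | 3-ethynyl-2,5,6-trimethoxyphenol | C#Cc1cc(OC)c(OC)c(O)c1OC | intermediate
10 | carbon monoxide | [C-]#[O+] | starting material
11 | 1-(2-hydroxy-4,5,6-trimethoxyphenyl)-3-(3-hydroxy-2,4,5-trimethoxyphenyl)prop-2-yn-1-one | O=C(C#Cc1cc(OC)c(OC)c(O)c1OC)c1c(O)cc(OC)c(OC)c1OC | intermediate (not isolated)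
12 | 3-(diethylamino)-1-(2-hydroxy-4,5,6-trimethoxyphenyl)-3-(3-hydroxy-2,4,5-trimethoxyphenyl)prop-2-en-1-one (E/Z interconverting, geometry not fixed) | CCN(CC)C(=CC(=O)c1c(O)cc(OC)c(OC)c1OC)c1cc(OC)c(OC)c(O)c1OC | intermediate (not isolated)
13 | 3'-hydroxy-5,6,7,2',4',5'-hexamethoxyflavone [2-(3-hydroxy-2,4,5-trimethoxyphenyl)-5,6,7-trimethoxy-4H-chromen-4-one] | COc1cc(-c2cc(=O)c3c(OC)c(OC)c(OC)cc3o2)c(OC)c(O)c1OC | intermediate
14 | 5-O,3'-O-bis(dichloroboryl) derivative of psiadiarabicin | COc1cc(-c2cc(=O)c3c(OB(Cl)Cl)c(OC)c(OC)cc3o2)c(OC)c(OB(Cl)Cl)c1OC | intermediate (not isolated)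
15 | psiadiarabicin [5-hydroxy-2-(3-hydroxy-2,4,5-trimethoxyphenyl)-6,7-dimethoxy-4H-chromen-4-one] | COc1cc(-c2cc(=O)c3c(O)c(OC)c(OC)cc3o2)c(OC)c(O)c1OC | target

**Total step count:** 6
**Longest linear sequence:** 5 steps (steps 2, 3, 4, 5, 6)

**Steps most likely to fail**

1. Step 5. Oxidative addition and CO capture at the doubly ortho-substituted, electron-rich C–I bond may be slow. That would leave room for direct alkyne transfer without CO (benzofuran formation), for amine capture of the acylpalladium, or for 5-exo closure. The fallback uses no palladium and brings in the C4 carbon as a formyl group; it sets out from 1 and 9 and comes back at 11. Phenol 1 would be ortho-formylated (MgCl2, Et3N, paraformaldehyde, MeCN, reflux) to 6-hydroxy-2,3,4-trimethoxybenzaldehyde F1. Alkyne 9 would be converted with n-BuLi (2 equiv, THF, −78 °C) into its O,C-dilithio derivative F2. F1, its phenol first deprotonated with LiHMDS, would be added to F2, and an AcOH quench should give racemic 1-(2-hydroxy-4,5,6-trimethoxyphenyl)-3-(3-hydroxy-2,4,5-trimethoxyphenyl)prop-2-yn-1-ol F3, whose carbinol centre is removed in the next operation. MnO2 (CH2Cl2, rt) should oxidise F3 to ynone 11, which would be closed to 13 with Et2NH and DBU at 40 °C as in step 5.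

2. Step 3. Deprotonation may occur in part at C6 next to the alkyne, or the organolithium may add across the aryl alkyne at the temperature that deprotonation needs. The fallback fixes the site by electrophilic substitution instead of by C–H acidity; it sets out from 5 and comes back at 6. NBS (MeCN, 0 °C) should brominate C3, the only position activated by two ortho methoxy groups, to give [(3-bromo-2,4,5-trimethoxyphenyl)ethynyl]triisopropylsilane F4. Bromine–lithium exchange (n-BuLi, THF, −78 °C) would then generate aryllithium 6 at low temperature, and borylation and oxidation would continue to 8 as in step 3.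

3. Step 6. Further methyl groups may be lost, either by boron bound at O3' delivering cleavage to the adjacent 2'- or 4'-methoxy group, or by continued cleavage at C6 once the C5 chelate exists. The fallback masks the 3'-oxygen as an electron-poor ester so that no boron phenoxide can form on ring B; it sets out from 13 and comes back at 15. Acetylation (Ac2O, DMAP, pyridine, rt) should give 3'-acetoxy-5,6,7,2',4',5'-hexamethoxyflavone F5. BCl3 (1.2 equiv, CH2Cl2, −78 → 0 °C) would then cleave only the chelated C5 methyl ether via the 5-O-dichloroboryl chelate F6. Water work-up should give 3'-acetoxy-5-hydroxy-6,7,2',4',5'-pentamethoxyflavone F7, and methanolysis (K2CO3, MeOH, rt) would release 15.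

**Further compounds**
F1 | step 5 | 6-hydroxy-2,3,4-trimethoxybenzaldehyde | O=Cc1c(O)cc(OC)c(OC)c1OC
F2 | step 5 | O,C-dilithio derivative of 9 (lithium 3-(lithioethynyl)-2,5,6-trimethoxyphenolate) | [Li]C#Cc1cc(OC)c(OC)c(O[Li])c1OC
F3 | step 5 | racemic 1-(2-hydroxy-4,5,6-trimethoxyphenyl)-3-(3-hydroxy-2,4,5-trimethoxyphenyl)prop-2-yn-1-ol | OC(C#Cc1cc(OC)c(OC)c(O)c1OC)c1c(O)cc(OC)c(OC)c1OC
F4 | step 3 | [(3-bromo-2,4,5-trimethoxyphenyl)ethynyl]triisopropylsilane | COc1cc(C#C[Si](C(C)C)(C(C)C)C(C)C)c(OC)c(Br)c1OC
F5 | step 6 | 3'-acetoxy-5,6,7,2',4',5'-hexamethoxyflavone | COc1cc(-c2cc(=O)c3c(OC)c(OC)c(OC)cc3o2)c(OC)c(OC(C)=O)c1OC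
F6 | step 6 | 5-O-dichloroboryl chelate of 3'-acetoxy-5-hydroxy-6,7,2',4',5'-pentamethoxyflavone | COc1cc(-c2cc(=O)c3c(OB(Cl)Cl)c(OC)c(OC)cc3o2)c(OC)c(OC(C)=O)c1OC
F7 | step 6 | 3'-acetoxy-5-hydroxy-6,7,2',4',5'-pentamethoxyflavone | COc1cc(-c2cc(=O)c3c(O)c(OC)c(OC)cc3o2)c(OC)c(OC(C)=O)c1OC
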